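**Remark on the chemistry:** the target has no stereogenic element. Polycarbonyl compounds (6, 7, 14) are drawn in the all-keto form although they will exist largely as enols, and 7 may sit partly as its cyclic hemiketal.

## The problem

The target 17 is a linear array of three rings: resorcinol ring A and phenol ring B are joined through a ketone, and ring B is joined through a methylene to ring C, a 4-hydroxy-2-pyranone. It has no stereocentre, so nothing has to be controlled in space and no centre can steer another; the difficulties are regiochemical and chemoselective. The ketone carbon lies between four ortho substituents (ethyl and hydroxyl on ring A, hydroxyl and the CH2 arm on ring B), which makes the union of two finished rings at this carbon the sterically worst bond construction in the molecule. Ring A must carry acyl, ethyl and two hydroxyls in a fixed 1,2,4,6 pattern, with ethyl and one hydroxyl both next to the acyl carbon. Ring C is a vinylogous acid whose lactone opens in aqueous alkali, and once its carbonyl array exists the methylene between rings B and C is activated and could condense onto the diaryl ketone, so ring C has to be built late and without base. A phenoxide of ring A ortho to the ketone can displace an ortho alkoxy group of ring B in hot base to close a xanthone, and the free resorcinol does not tolerate oxidants, so basic steps must stay mild and the phenols must be masked before any oxidation. The feature that opens the molecule is the substitution of ring A: oxygen on C4 and C6, and the acyl-bearing C1 and the ethyl-bearing C2 as neighbours. This is the pattern left when the C2 methylene of a 1,3,5,7-tetracarbonyl chain ending in an ethyl ketone closes onto C7, so ring A can be grown on a ketone that is already attached to ring B.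

## Retrosynthesis

**17 to 16.** The three aryl O–H bonds of 17 are traced back to O–CH3 bonds in 16. Methyl is chosen because the ring B oxygen already arrives as a methyl ether in starting ester 1, and because two of the three ethers lie ortho to the ketone, where chelation eases cleavage by a boron trihalide. Carrying free phenols through the end game is excluded by the oxidation and enolate steps. The forward step must remove three methyl groups without opening ring C.

**16 to 14.** Ring C is opened at its O1–C2 lactone bond. The precursor is keto-dioxinone 14, which on heating passes through acylketene 15; the enol oxygen of the neighbouring ketone then closes the ring. The neighbouring cut, base-mediated lactonization of an open 3,5-dioxo ester, would put base next to the activated CH2 between ring B and the new carbonyl at a stage where it could condense onto the diaryl ketone. The thermal route is neutral. It asks only for clean cycloreversion and intramolecular capture.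

**14 to 11 and 12.** The bond between the arylacetyl carbonyl carbon and the exocyclic carbon of the dioxinone is cut. This gives arylacetic acid 11, used as its imidazolide 13, and purchasable dioxinone 12, which brings four of the five carbons of ring C in one piece. The forward reaction needs C-acylation of the dienolate of 12 to outrun enolization of 13.

**11 to 10 to 9.** No skeletal bond is cut. Acid 11 is the oxidation product of primary alcohol 10, and 10 is the bis(methyl ether) of diphenol 9. The primary alcohol is left unprotected throughout: it is inert to aqueous alkali and to carbonate with a methylating agent, so a protecting group would add two steps and guard nothing. The forward steps need phenol-selective O-alkylation and an oxidation that stops at the acid without touching the electron-rich ring.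

**9 to 7 (key disconnection).** Ring A is opened at the bond between its acyl-bearing carbon and its ethyl-bearing carbon, and its two phenolic carbons are returned to ketones. This reveals tetraketone 7. The neighbouring cut, the aryl–carbonyl bond, would require two fully ortho-substituted partners to meet at the ketone carbon. Here the ketone is already in place in 7, flanked by only one substituted ring, and ring A does not yet exist. The precursor is an open chain with one aromatic ring instead of two. The forward reaction must be an aldol fold that uses C2 as donor and C7 as acceptor and no other pair.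

**7 to 6 and 3.** The bond between the aryl ketone carbon and C2 of the chain is cut, and the hydroxyethyl arm is joined to the acyl carbon as a lactone. This gives lactone 3 and triketone 6. A lactone is preferred over an open 2,6-disubstituted benzoate because its planar, strained ester is a much better acyl donor, and ring opening releases the arm as the free alcohol in the same event. The forward reaction needs the trianion of 6 to react through its methyl terminus and to add to the carbonyl of 3 faster than it removes a benzylic proton.

**6 to 4 and 5; 3 to 1.** Triketone 6 is cut between C5 and C6 into diketone 4 and ester 5, a terminal acylation of a diketone dianion. Lactone 3 is cut at the bond between its two ring CH2 groups and at the ring O–C(=O) bond, which leads to toluate ester 1 and a one-carbon oxygen electrophile, with hydroxy ester 2 as the intermediate. All four starting materials are purchasable.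

## Roads not taken

**Alternative 1:** ring C by intermolecular cycloaddition of an acylketene with a ketene acetal.
- Cut: the C3–C4 and O1–C2 bonds of ring C.
- Forward key step: 6-{[2-(2-ethyl-4,6-dimethoxybenzoyl)-3-methoxyphenyl]methyl}-2,2-dimethyl-4H-1,3-dioxin-4-one A1 is heated in toluene and undergoes cycloreversion to the acylketene 4-[2-(2-ethyl-4,6-dimethoxybenzoyl)-3-methoxyphenyl]but-1-ene-1,3-dione A2. This combines with 1,1-diethoxyethene A3 and, after loss of one ethoxy group, gives 2-ethoxy-6-{[2-(2-ethyl-4,6-dimethoxybenzoyl)-3-methoxyphenyl]methyl}-4H-pyran-4-one A4. The final dealkylation would remove the ethyl group with the methyl groups, since the 2-hydroxy-4-pyranone so formed is the tautomer of the required ring C.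
- Merits: the step is neutral and involves no enolate next to the arylacetyl carbonyl. In this respect it is better than the chosen end game, whose step 7 carries an enolization risk.
- Weak points: the intermolecular trap must outrun dimerization of A2, and A3 is moisture-sensitive and needed in excess. Decisively, the step does nothing for ring A or the tetra-ortho-substituted ketone: A1 already contains the whole benzophenone, which would have to come from a crowded aryl–carbonyl coupling or from the fold used here.
- Comparison: the chosen plan's key step solves the hardest bond. Its end game from acid 11 is of equal length and uses the same acylketene reactivity intramolecularly (15), with no second component.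

**Alternative 2:** ring B by a formal [3+3] cyclocondensation.
- Cut: two bonds of ring B, one from the acyl-bearing carbon to the arm-bearing carbon and one between the two CH carbons next to the hydroxyl-bearing carbon.
- Forward key step: 1-(2-ethyl-4,6-dimethoxyphenyl)butane-1,3-dione A5 is converted into 1-(2-ethyl-4,6-dimethoxyphenyl)-1,3-bis[(trimethylsilyl)oxy]buta-1,3-diene A6. TiCl4 joins A6 to 5-(benzyloxy)-1,1-dimethoxypentan-3-one A7: the terminal CH2 of A6 bonds to the acetal carbon and its central carbon to the ketone carbon. Loss of methanol and water gives {2-[2-(benzyloxy)ethyl]-6-hydroxyphenyl}(2-ethyl-4,6-dimethoxyphenyl)methanone A8.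
- Merits: ring B, the ketone and both ortho substituents arise in one convergent step. The ring B phenol emerges free while ring A is etherified, a differentiation the chosen plan does not offer (17 does not need it). The step count to the benzophenone stage is about the same as the four steps to 9.
- Weak points: the central carbon of A6, flanked by a 2,6-disubstituted aryl group, must attack an aliphatic ketone to make the most crowded bond. The β-benzyloxy ketone A7 can eliminate or lose its benzyl group under TiCl4. Aryl-diketone dienes such as A6 are less nucleophilic and more labile than the ester-derived dienes for which this cyclization is best established. A5 still needs a regioselective acylation of the ring A arene.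
- Comparison: in the chosen plan the hindered carbonyl is never the site of an intermolecular attack by a hindered partner, no Lewis-acid-labile group is carried, and the substitution pattern of ring A follows from the fold.

**Alternative 3:** ring B from 3-hydroxy-2-pyranone with loss of CO2.
- Cut: the ring B bonds from the hydroxyl-bearing carbon to the acyl-bearing carbon and from the arm-bearing carbon to its neighbouring CH.
- Forward key step: 3-hydroxy-2H-pyran-2-one A9 and the ynone 5-{[tert-butyl(dimethyl)silyl]oxy}-1-(2-ethyl-4,6-dimethoxyphenyl)pent-2-yn-1-one A10 are heated with catalytic triethylamine. Cycloaddition and decarboxylative aromatization give [2-(2-{[tert-butyl(dimethyl)silyl]oxy}ethyl)-6-hydroxyphenyl](2-ethyl-4,6-dimethoxyphenyl)methanone A11.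
- Merits: the regiochemistry is electronically matched, since the remote diene terminus of deprotonated A9 adds to the β-carbon of A10. One step delivers ring B with hydroxyl and arm flanking the ketone. A9 is purchasable. The route to the benzophenone stage is as short as the chosen one or a step shorter.
- Weak points: base-catalysed cycloadditions of A9 are established mainly for reactive alkenes, and a β-alkyl ynone with a di-ortho-substituted aroyl group is a slow, hindered dienophile. The amine or the acidic hydroxyl of A9 can instead add conjugately to A10. A10 itself needs about three steps from a ring A arene and carries a silyl ether to be removed later.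
- Comparison: the chosen plan needs no protecting group on the arm and rests on enolate acylations and an aldol with close polyketide-type precedent. Its own weak point, the handling of free polyketone 7, is confined to one intermediate.

Key step: step 4

## Route

**Step 1**
Reactants: 1 ethyl 2-methoxy-6-methylbenzoate
Product: 3 8-methoxy-3,4-dihydro-1H-isochromen-1-one, via hydroxy ester 2 (not isolated)
Conditions: LiN(i-Pr)2 (1.2 equiv), THF, −78 °C; CH2O (gas), −78 °C → rt; 1 M HCl, rt
Reagents that add atoms: formaldehyde, C=O
Why: Lateral (benzylic) lithiation of the ortho-toluate gives a stabilised benzylic anion that is hydroxymethylated by formaldehyde; the alkoxide of 2 then closes onto the neighbouring ester (lactonization), which the acidic work-up completes.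

**Step 2**
Reactants: 4 pentane-2,4-dione; 5 methyl propanoate
Product: 6 octane-2,4,6-trione
Conditions: 4 (2.2 equiv), LiN(i-Pr)2 (4.4 equiv), THF, 0 °C; 5 (1.0 equiv), 0 °C → rt; cold 1 M HCl
Reagents that add atoms: none
Why: Claisen acylation of the terminal carbanion of the diketone 1,3-dianion by an aliphatic ester, the standard entry to 1,3,5-triketones; the excess dianion takes up the acidic proton of the product, so the triketone is not acylated a second time.

**Step 3**
Reactants: 6 octane-2,4,6-trione; 3 8-methoxy-3,4-dihydro-1H-isochromen-1-one
Product: 7 1-[2-(2-hydroxyethyl)-6-methoxyphenyl]nonane-1,3,5,7-tetraone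
Conditions: 6 (2.0 equiv), LiN(i-Pr)2 (6.0 equiv), THF, 0 °C; 3 (1.0 equiv), −40 → 0 °C; AcOH, −40 °C, then pH 6 phosphate buffer
Reagents that add atoms: none
Why: Claisen-type acylation of a 1,3,5-triketone trianion: the last-formed, most nucleophilic carbanion lies on the methyl terminus (CH3 is deprotonated in preference to the CH2 of the ethyl group) and opens the lactone, a better acyl donor than an open 2,6-disubstituted benzoate; the product stays a polyanion until the buffered quench, which avoids acid-catalysed closure of the freed hydroxyl onto C1.

**Step 4**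
Reactants: 7 1-[2-(2-hydroxyethyl)-6-methoxyphenyl]nonane-1,3,5,7-tetraone
Product: 9 (2-ethyl-4,6-dihydroxyphenyl)[2-(2-hydroxyethyl)-6-methoxyphenyl]methanone, via cyclic aldol adduct 8 (not isolated)
Conditions: KOH (1 M aq.), N2, 0 °C → rt; then 1 M HCl to pH 5, 0 °C
Reagents that add atoms: none
Why: In aqueous KOH 7 is a polyenolate in which any hemiketal between the hydroxyethyl arm and C1 has opened; the carbanion at C2, flanked by the aryl ketone and the C3 carbonyl, adds to the C7 carbonyl of the ethyl ketone to give aldol 8, which loses water by E1cB elimination and enolizes at the former C3 and C5 carbonyls to the aromatic ring. The closest known reaction type is the base-mediated intramolecular aldol condensation of 1-aryl-1,3,5,7-tetraketones to 2-acylresorcinols, the laboratory counterpart of the polyketide fold. Ring A closes in a 6-exo-trig mode with the enolate double bond inside the forming ring. No stereocentre is created in 9; the two of 8 are transient and vanish on aromatization. The step needs regioselectivity between this fold and the reverse one (C6 onto C1), and it is secured because the aryl ketone is twisted and shielded by its methoxy and hydroxyethyl neighbours while the ethyl ketone is unhindered and more electrophilic; the CH2 of the ethyl group is only singly activated, is not ionized in dilute alkali and cannot serve as donor. Chemoselectivity against retro-Claisen cleavage of the chain and against displacement of the ring B methoxy group by the new ortho phenoxide (xanthone closure) rests on dilute base at room temperature, since both processes need heat. The primary alcohol is a spectator, because an alkoxide cannot add productively to the enolized C1.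

**Step 5**
Reactants: 9 (2-ethyl-4,6-dihydroxyphenyl)[2-(2-hydroxyethyl)-6-methoxyphenyl]methanone
Product: 10 (2-ethyl-4,6-dimethoxyphenyl)[2-(2-hydroxyethyl)-6-methoxyphenyl]methanone
Conditions: MeI (4 equiv), K2CO3 (3 equiv), acetone, 50 °C
Reagents that add atoms: iodomethane, CI
Why: Williamson O-methylation of the two phenols; K2CO3 does not deprotonate the primary alcohol, which therefore stays free, and the moderate temperature keeps the ortho phenoxide from displacing the ring B methoxy group.

**Step 6**
Reactants: 10 (2-ethyl-4,6-dimethoxyphenyl)[2-(2-hydroxyethyl)-6-methoxyphenyl]methanone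
Product: 11 [2-(2-ethyl-4,6-dimethoxybenzoyl)-3-methoxyphenyl]acetic acid
Conditions: TEMPO (0.2 equiv), PhI(OAc)2 (2.5 equiv), MeCN–H2O (1:1), rt
Reagents that add atoms: water, O
Why: Nitroxyl-catalysed oxidation with PhI(OAc)2 as terminal oxidant takes the primary alcohol through the aldehyde hydrate to the carboxylic acid under near-neutral, metal-free conditions that leave the aryl methyl ethers and the hindered ketone untouched.

**Step 7**
Reactants: 11 [2-(2-ethyl-4,6-dimethoxybenzoyl)-3-methoxyphenyl]acetic acid; 12 2,2,6-trimethyl-4H-1,3-dioxin-4-one
Product: 14 6-{3-[2-(2-ethyl-4,6-dimethoxybenzoyl)-3-methoxyphenyl]-2-oxopropyl}-2,2-dimethyl-4H-1,3-dioxin-4-one, via acyl imidazolide 13 (not isolated)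
Conditions: 11, 1,1'-carbonyldiimidazole (1.1 equiv), THF, rt; 12 (3 equiv), LiN(SiMe3)2 (3 equiv), THF, −78 °C; add 13, −78 °C; AcOH, −78 °C
Reagents that add atoms: none
Why: The acid is activated as imidazolide 13 and acylates the γ-carbon of the lithium dienolate of 12 (Claisen-type C-acylation, the standard entry to 6-(2-oxoalkyl)dioxinones); excess dienolate absorbs the acidic product proton and the liberated imidazole, and the low temperature favours carbonyl addition over enolization of 13.

**Step 8**
Reactants: 14 6-{3-[2-(2-ethyl-4,6-dimethoxybenzoyl)-3-methoxyphenyl]-2-oxopropyl}-2,2-dimethyl-4H-1,3-dioxin-4-one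
Product: 16 6-{[2-(2-ethyl-4,6-dimethoxybenzoyl)-3-methoxyphenyl]methyl}-4-hydroxy-2H-pyran-2-one, via acylketene 15 (not isolated)
Conditions: PhMe (0.02 M), 110 °C
Reagents that add atoms: none
Why: Thermal retro-[4+2] cleavage of the dioxinone releases acetone and acylketene 15, whose neighbouring ketone enol adds through oxygen to the ketene carbon and closes the 4-hydroxy-2-pyranone; the medium is neutral, so the CH2 between rings B and C is never deprotonated next to the diaryl ketone.

**Step 9**
Reactants: 16 6-{[2-(2-ethyl-4,6-dimethoxybenzoyl)-3-methoxyphenyl]methyl}-4-hydroxy-2H-pyran-2-one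
Product: 17 6-{[2-(2-ethyl-4,6-dihydroxybenzoyl)-3-hydroxyphenyl]methyl}-4-hydroxy-2H-pyran-2-one
Conditions: BBr3 (10 equiv), CH2Cl2, −78 °C → rt; H2O, 0 °C
Reagents that add atoms: none
Why: Lewis-acid cleavage of aryl methyl ethers by BBr3 (boron coordination, then bromide attack at methyl); the two ethers ortho to the ketone are assisted by chelation and the para ether follows at room temperature, while ring C is carried as a boron enolate and returns on hydrolysis.

## Compound list

1 | ethyl 2-methoxy-6-methylbenzoate | CCOC(=O)c1c(C)cccc1OC | starting material
2 | ethyl 2-(2-hydroxyethyl)-6-methoxybenzoate (formed as its lithium alkoxide) | CCOC(=O)c1c(OC)cccc1CCO | intermediate (not isolated)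
3 | 8-methoxy-3,4-dihydro-1H-isochromen-1-one | COc1cccc2CCOC(=O)c12 | intermediate
4 | pentane-2,4-dione | CC(=O)CC(C)=O | starting material
5 | methyl propanoate | CCC(=O)OC | starting material
6 | octane-2,4,6-trione | CCC(=O)CC(=O)CC(C)=O | intermediate
7 | 1-[2-(2-hydroxyethyl)-6-methoxyphenyl]nonane-1,3,5,7-tetraone | CCC(=O)CC(=O)CC(=O)CC(=O)c1c(OC)cccc1CCO | intermediate
8 | 5-ethyl-5-hydroxy-4-[2-(2-hydroxyethyl)-6-methoxybenzoyl]cyclohexane-1,3-dione (mixture of stereoisomers) | CCC1(O)CC(=O)CC(=O)C1C(=O)c1c(OC)cccc1CCO | intermediate (not isolated)
9 | (2-ethyl-4,6-dihydroxyphenyl)[2-(2-hydroxyethyl)-6-methoxyphenyl]methanone | CCc1cc(O)cc(O)c1C(=O)c1c(OC)cccc1CCO | intermediate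
10 | (2-ethyl-4,6-dimethoxyphenyl)[2-(2-hydroxyethyl)-6-methoxyphenyl]methanone | CCc1cc(OC)cc(OC)c1C(=O)c1c(OC)cccc1CCO | intermediate
11 | [2-(2-ethyl-4,6-dimethoxybenzoyl)-3-methoxyphenyl]acetic acid | CCc1cc(OC)cc(OC)c1C(=O)c1c(OC)cccc1CC(=O)O | intermediate
12 | 2,2,6-trimethyl-4H-1,3-dioxin-4-one | CC1=CC(=O)OC(C)(C)O1 | starting material
13 | 2-[2-(2-ethyl-4,6-dimethoxybenzoyl)-3-methoxyphenyl]-1-(1H-imidazol-1-yl)ethan-1-one | CCc1cc(OC)cc(OC)c1C(=O)c1c(OC)cccc1CC(=O)n1ccnc1 | intermediate (not isolated)
14 | 6-{3-[2-(2-ethyl-4,6-dimethoxybenzoyl)-3-methoxyphenyl]-2-oxopropyl}-2,2-dimethyl-4H-1,3-dioxin-4-one | CCc1cc(OC)cc(OC)c1C(=O)c1c(OC)cccc1CC(=O)CC1=CC(=O)OC(C)(C)O1 | intermediate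
15 | 6-[2-(2-ethyl-4,6-dimethoxybenzoyl)-3-methoxyphenyl]hex-1-ene-1,3,5-trione | CCc1cc(OC)cc(OC)c1C(=O)c1c(OC)cccc1CC(=O)CC(=O)C=C=O | intermediate (not isolated)
16 | 6-{[2-(2-ethyl-4,6-dimethoxybenzoyl)-3-methoxyphenyl]methyl}-4-hydroxy-2H-pyran-2-one | CCc1cc(OC)cc(OC)c1C(=O)c1c(OC)cccc1Cc1cc(O)cc(=O)o1 | intermediate
17 | 6-{[2-(2-ethyl-4,6-dihydroxybenzoyl)-3-hydroxyphenyl]methyl}-4-hydroxy-2H-pyran-2-one | CCc1cc(O)cc(O)c1C(=O)c1c(O)cccc1Cc1cc(O)cc(=O)o1 | target

## Step count and least certain steps

Total step count: 9. Longest linear sequence: 8 steps (1 → 3 → 7 → 9 → 10 → 11 → 14 → 16 → 17); step 2 is a one-step side branch that joins at step 3.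

**Step 4 (key step).** Hydroxide-induced retro-Claisen cleavage of the polyketone chain may compete with ring closure. The reaction may stall at aldol 8 if elimination is slow. Closure may also occur in the reverse fold (C6 onto C1) if the aryl ketone is less shielded than expected. The fallback forms the aryl–carbonyl bond instead of ring A; it sets out from lactone 3 and comes back at 10. 1-Ethyl-3,5-dimethoxybenzene F1 is brominated with NBS in MeCN, ortho to ethyl and para to a methoxy group, to give 2-bromo-1-ethyl-3,5-dimethoxybenzene F2. Bromine–lithium exchange (n-BuLi, THF, −78 °C) gives (2-ethyl-4,6-dimethoxyphenyl)lithium F3. F3 should add once to the carbonyl of 3, since the cyclic lithium hemiketal resists a second addition, and give 10 after aqueous work-up. This path is shorter, but it makes the tetra-ortho-substituted ketone by intermolecular attack of a 2,6-disubstituted aryllithium, with proton abstraction at C4 of 3 as competitor; it is therefore held in reserve.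

**Step 3.** Proton transfer from the benzylic C4 of the lactone to the strongly basic trianion, followed by β-elimination of the carboxylate, may compete with carbonyl addition. Acylation may also occur through the ethyl-side CH2, or the trilithium salt may aggregate and react sluggishly. During work-up the freed hydroxyl may close onto C1 and dehydrate. The fallback reverses the order of chain assembly; it sets out from 3 (with 4) and comes back at 7. The dianion of 4 (LiN(i-Pr)2, 2 equiv), a smaller and better-behaved nucleophile, opens 3 to give 1-[2-(2-hydroxyethyl)-6-methoxyphenyl]hexane-1,3,5-trione F4. The tetralithio derivative of F4 (alkoxide plus trianion), whose only terminal carbanion is the methyl carbon, is then acylated with ester 5 to give 7. Any O-propanoate formed at the alkoxide would be cleaved in the aqueous alkali of step 4.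

**Step 7.** Enolization of imidazolide 13 at its doubly benzylic CH2 (ketene formation, self-condensation) may outrun C-acylation of the dienolate. The fallback replaces the acylation by an aldol addition followed by oxidation; it sets out from 10 and comes back at 14. Alcohol 10 is oxidized with Dess–Martin periodinane to [2-(2-ethyl-4,6-dimethoxybenzoyl)-3-methoxyphenyl]acetaldehyde F5. Dioxinone 12 is converted (LiN(SiMe3)2, Me3SiCl) into its silyl dienol ether [(2,2-dimethyl-4-methylidene-4H-1,3-dioxin-6-yl)oxy](trimethyl)silane F6. A vinylogous Mukaiyama aldol addition of F6 to F5 (BF3·OEt2, CH2Cl2, −78 °C) gives racemic 6-{3-[2-(2-ethyl-4,6-dimethoxybenzoyl)-3-methoxyphenyl]-2-hydroxypropyl}-2,2-dimethyl-4H-1,3-dioxin-4-one F7. Oxidation of F7 with Dess–Martin periodinane gives 14.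

**Step 9.** Cleavage of the non-chelated para ether may be incomplete. Prolonged exposure to the strong Lewis acid may cause condensation of ring C or of the freed ortho phenol onto the activated ketone, or opening of the lactone. The fallback changes the protecting groups on ring A so that a milder reagent suffices; it sets out from 9 and comes back at 17.
- Benzylation of 9 (BnBr, K2CO3, acetone) gives [2,4-bis(benzyloxy)-6-ethylphenyl][2-(2-hydroxyethyl)-6-methoxyphenyl]methanone F8.
- Oxidation as in step 6 gives {2-[2,4-bis(benzyloxy)-6-ethylbenzoyl]-3-methoxyphenyl}acetic acid F9.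
- Activation with 1,1'-carbonyldiimidazole gives 2-{2-[2,4-bis(benzyloxy)-6-ethylbenzoyl]-3-methoxyphenyl}-1-(1H-imidazol-1-yl)ethan-1-one F10, which acylates the dienolate of 12 to 6-(3-{2-[2,4-bis(benzyloxy)-6-ethylbenzoyl]-3-methoxyphenyl}-2-oxopropyl)-2,2-dimethyl-4H-1,3-dioxin-4-one F11.
- Heating in toluene passes through 6-{2-[2,4-bis(benzyloxy)-6-ethylbenzoyl]-3-methoxyphenyl}hex-1-ene-1,3,5-trione F12 to 6-({2-[2,4-bis(benzyloxy)-6-ethylbenzoyl]-3-methoxyphenyl}methyl)-4-hydroxy-2H-pyran-2-one F13.
- BCl3 with pentamethylbenzene as cation scavenger (CH2Cl2, −78 → 0 °C) should remove both benzyl groups and the chelated ring B methyl ether, giving 17.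

## Further compounds

F1 | step 4 | 1-ethyl-3,5-dimethoxybenzene | CCc1cc(OC)cc(OC)c1
F2 | step 4 | 2-bromo-1-ethyl-3,5-dimethoxybenzene | CCc1cc(OC)cc(OC)c1Br
F3 | step 4 | (2-ethyl-4,6-dimethoxyphenyl)lithium | [Li]c1c(CC)cc(OC)cc1OC
F4 | step 3 | 1-[2-(2-hydroxyethyl)-6-methoxyphenyl]hexane-1,3,5-trione | CC(=O)CC(=O)CC(=O)c1c(OC)cccc1CCO
F5 | step 7 | [2-(2-ethyl-4,6-dimethoxybenzoyl)-3-methoxyphenyl]acetaldehyde | CCc1cc(OC)cc(OC)c1C(=O)c1c(OC)cccc1CC=O
F6 | step 7 | [(2,2-dimethyl-4-methylidene-4H-1,3-dioxin-6-yl)oxy](trimethyl)silane | C=C1C=C(O[Si](C)(C)C)OC(C)(C)O1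
F7 | step 7 | 6-{3-[2-(2-ethyl-4,6-dimethoxybenzoyl)-3-methoxyphenyl]-2-hydroxypropyl}-2,2-dimethyl-4H-1,3-dioxin-4-one (racemic) | CCc1cc(OC)cc(OC)c1C(=O)c1c(OC)cccc1CC(O)CC1=CC(=O)OC(C)(C)O1
F8 | step 9 | [2,4-bis(benzyloxy)-6-ethylphenyl][2-(2-hydroxyethyl)-6-methoxyphenyl]methanone | CCc1cc(OCc2ccccc2)cc(OCc2ccccc2)c1C(=O)c1c(OC)cccc1CCO
F9 | step 9 | {2-[2,4-bis(benzyloxy)-6-ethylbenzoyl]-3-methoxyphenyl}acetic acid | CCc1cc(OCc2ccccc2)cc(OCc2ccccc2)c1C(=O)c1c(OC)cccc1CC(=O)O
F10 | step 9 | 2-{2-[2,4-bis(benzyloxy)-6-ethylbenzoyl]-3-methoxyphenyl}-1-(1H-imidazol-1-yl)ethan-1-one | CCc1cc(OCc2ccccc2)cc(OCc2ccccc2)c1C(=O)c1c(OC)cccc1CC(=O)n1ccnc1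
F11 | step 9 | 6-(3-{2-[2,4-bis(benzyloxy)-6-ethylbenzoyl]-3-methoxyphenyl}-2-oxopropyl)-2,2-dimethyl-4H-1,3-dioxin-4-one | CCc1cc(OCc2ccccc2)cc(OCc2ccccc2)c1C(=O)c1c(OC)cccc1CC(=O)CC1=CC(=O)OC(C)(C)O1
F12 | step 9 | 6-{2-[2,4-bis(benzyloxy)-6-ethylbenzoyl]-3-methoxyphenyl}hex-1-ene-1,3,5-trione | CCc1cc(OCc2ccccc2)cc(OCc2ccccc2)c1C(=O)c1c(OC)cccc1CC(=O)CC(=O)C=C=O
F13 | step 9 | 6-({2-[2,4-bis(benzyloxy)-6-ethylbenzoyl]-3-methoxyphenyl}methyl)-4-hydroxy-2H-pyran-2-one | CCc1cc(OCc2ccccc2)cc(OCc2ccccc2)c1C(=O)c1c(OC)cccc1Cc1cc(O)cc(=O)o1
A1 | alternative 1 | 6-{[2-(2-ethyl-4,6-dimethoxybenzoyl)-3-methoxyphenyl]methyl}-2,2-dimethyl-4H-1,3-dioxin-4-one | CCc1cc(OC)cc(OC)c1C(=O)c1c(OC)cccc1CC1=CC(=O)OC(C)(C)O1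
A2 | alternative 1 | 4-[2-(2-ethyl-4,6-dimethoxybenzoyl)-3-methoxyphenyl]but-1-ene-1,3-dione | CCc1cc(OC)cc(OC)c1C(=O)c1c(OC)cccc1CC(=O)C=C=O
A3 | alternative 1 | 1,1-diethoxyethene | C=C(OCC)OCC
A4 | alternative 1 | 2-ethoxy-6-{[2-(2-ethyl-4,6-dimethoxybenzoyl)-3-methoxyphenyl]methyl}-4H-pyran-4-one | CCc1cc(OC)cc(OC)c1C(=O)c1c(OC)cccc1Cc1cc(=O)cc(OCC)o1
A5 | alternative 2 | 1-(2-ethyl-4,6-dimethoxyphenyl)butane-1,3-dione | CCc1cc(OC)cc(OC)c1C(=O)CC(C)=O
A6 | alternative 2 | 1-(2-ethyl-4,6-dimethoxyphenyl)-1,3-bis[(trimethylsilyl)oxy]buta-1,3-diene | CCc1cc(OC)cc(OC)c1C(O[Si](C)(C)C)=CC(=C)O[Si](C)(C)C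
A7 | alternative 2 | 5-(benzyloxy)-1,1-dimethoxypentan-3-one | COC(OC)CC(=O)CCOCc1ccccc1
A8 | alternative 2 | {2-[2-(benzyloxy)ethyl]-6-hydroxyphenyl}(2-ethyl-4,6-dimethoxyphenyl)methanone | CCc1cc(OC)cc(OC)c1C(=O)c1c(O)cccc1CCOCc1ccccc1
A9 | alternative 3 | 3-hydroxy-2H-pyran-2-one | O=c1occcc1O
A10 | alternative 3 | 5-{[tert-butyl(dimethyl)silyl]oxy}-1-(2-ethyl-4,6-dimethoxyphenyl)pent-2-yn-1-one | CCc1cc(OC)cc(OC)c1C(=O)C#CCCO[Si](C)(C)C(C)(C)C
A11 | alternative 3 | [2-(2-{[tert-butyl(dimethyl)silyl]oxy}ethyl)-6-hydroxyphenyl](2-ethyl-4,6-dimethoxyphenyl)methanone | CCc1cc(OC)cc(OC)c1C(=O)c1c(O)cccc1CCO[Si](C)(C)C(C)(C)C
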